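The meeting on this flask opened with an easy subtraction.

    starting material + fresh carrier → target + spent carrier (k1 = 0.13 M⁻¹ s⁻¹)
    fresh carrier + impurity → spent catalyst (k2 = 19 M⁻¹ s⁻¹)
    crystals ⇌ target, rate k3*(cs3 - [target]) while solid is left; crystals form when [target] > cs3 (cs3 = 6.9 mM, k3 = 0.0068 s⁻¹)
    spent carrier + salt in the second phase ⇌ fresh carrier + spent salt in the second phase (K4 = 1.4, k4 = 0.15 M⁻¹ s⁻¹)

starting material 10 mM; salt in the second phase 0.950 equiv; spent carrier 2.5 mol%; impurity 0.12 mM; time 8.0 h; volume of the second phase over the first 0.50

- for target the crystals are counted in
- in the second phase: salt in the second phase, spent salt in the second phase; everything else is in the first
- charges count per volume of the first phase; a concentration in a rate is the amount of a species over the volume of its own phase; every rate counts per litre of the first phase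
- as a solid, counted per litre of solution: crystals
- run time (flask): 8.0 h

* target and crystals together at 8.0 h, in percent of the starting material charged
* the change that raises the amount of target and crystals together at 8.0 h, in percent of the starting material charged most ("none" if none brings more than 2 percentage points) (oak / larch / cedar / none)
* amount of target and crystals together at 8.0 h, in percent of the starting material charged, after larch

I reported that the second step halves fresh carrier in 0.084 h, far shorter than the run. So I took the impurity off the charged carrier at once, which leaves 0.130 mM of working carrier.

I argued next that the first step and the exchange act in 0.15 h and 0.068 h, also far shorter than the run, so the carrier keeps to a steady round. I therefore proposed one quantity, the round rate (the steady-state turnover rate). It is the first step's constant times [starting material] times the working carrier times the fresh share. The fresh share is the forward exchange frequency over the sum of that frequency, the backward exchange frequency and the first step's frequency. Salt counts over its own phase, so it starts at 19.0 mM, and the round rate starts at 0.418 mM h⁻¹.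

Held for 8.0 h, that gives 3.34 mM. But the rate falls as the charges are used, so I put that amount back and took the mean of the starting rate and the rate there, which gave 2.54 mM. Going round once more gave 2.72 mM. I committed to a yield between 25.4% and 27.2%.

That amount stays below the solubility, so I expected no crystals and no effect from oak (the solubility doubled) or larch (the dissolution coefficient doubled). Doubled salt, the change called cedar, lifts the starting rate to 0.495 mM h⁻¹, which I scaled to about 5.1 percentage points for cedar, against a threshold of 2 points.

The colleague who made the forecast then gave 26.5% for the yield, cedar as the best change and 26.5% after larch, holding that “only doubling the salt speeds the turnover by more than 2 points”.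

The simulation gives 26.0%, cedar with a gain of 5.5 points, and 26.0% after larch.

The neighbouring flask has 17 mM of starting material, with the same equivalents and loadings. Its impurity charge is unchanged, so its working carrier is 0.305 mM, its salt stands at 32.3 mM, and its round rate starts at 1.67 mM h⁻¹. Held for the same time, that rate gives 13.3 mM. The next two give 7.09 mM and 9.45 mM, both above the solubility, or 41.7% and 55.6% of its charge. Its run reads 46.8%. At 8.00 h this flask holds 0% as crystals, and the neighbouring flask holds 6.04% of its charge.

The constants used here belong to no real substance; the result is computed.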